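9.19 substrate half-lives fit into the run if the catalyst left by the impurity keeps working, and two chemists dispute that "if".

| flask | substrate | free catalyst | impurity | time |
|---|---|---|---|---|
| delta | 0.060 mM | 100 µM | 36 µM | 3.0 min |
| gamma | 0.12 mM | 100 µM | 36 µM | 3.0 min |
| eta | 0.25 mM | 100 µM | 36 µM | 3.0 min |
| zeta | 0.50 mM | 100 µM | 36 µM | 3.0 min |
| alpha | 1.0 mM | 100 µM | 36 µM | 3.0 min |

    substrate + free catalyst → catalyst intermediate A (k1 = 553 L mol⁻¹ s⁻¹)
    catalyst intermediate A → catalyst intermediate B (k2 = 10.7 s⁻¹)
    catalyst intermediate B → free catalyst + product (k3 = 0.896 s⁻¹)
    2 catalyst intermediate B → spent catalyst A (k4 = 16000 L mol⁻¹ s⁻¹)
    free catalyst + impurity → spent catalyst B (k5 = 1.46 × 10⁶ L mol⁻¹ s⁻¹)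

- in percentages every species weighs as the substrate in it: one spent catalyst A counts as two
- a doubled species enters its step squared and goes two at a time
- "hardly changes" means that all values lie within two and a half points (for a concentration: within two and a half percent of the largest)
- run time (delta): 3.0 min

* [product] at the end for delta, gamma, eta, zeta, alpha, in this order
* the course of these numbers from the first flask to the last (falls all the way / hardly changes / rises all the way / falls, then rises / rises, then falls)

The first chemist counts. In alpha the impurity takes free catalyst 95.0 times faster than the substrate does, so she writes off 0.360 of the catalyst charge at once. On her count the remaining 0.640 then consumes substrate in a pseudo-first-order way, with a half-life of 0.326 min. After 9.19 half-lives, 0.171 % of a charge is left. Her half-life contains no substrate charge, so she expects the row to copy the charges and keep rising.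

The second chemist watches catalyst intermediate B, which pairs off at a rate that goes with its square. I reckon his view this way. While the release step carries intermediate B away, its level is the binding rate over the release constant, and each pairing removes two catalyst units. Dividing that loss by the substrate rate and integrating over the charge, the catalyst concentration cancels. The fraction of working catalyst surviving once the substrate is used up is the exponential of minus the squared ratio of substrate charge to spoiling charge. The spoiling charge, the release constant over the root of the product of the binding and pairing constants, is 3.01 catalyst charges.

By this estimate delta, at 0.600 catalyst charges, keeps 96.1 % of its working catalyst once its substrate is used up. For eta, at 2.50, the estimate is 50.2 %, and for zeta, at 5.00, it is 6.36 %. The rule breaks down at the start of alpha: there the release level would be 0.395 of the catalyst charge, above the 0.280 at which pairing matches release. At the start of zeta the level would be 0.197, still below that mark. My reckoning gives survival, not a row.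

The forecast takes the second side, with its own numbers: 0.057 mM, 0.108 mM, 0.215 mM, 0.38 mM, 0.33 mM, a course that rises, then falls. Its ground is that at high loading “its second-order loss kills the catalyst before the substrate is used”.

The simulation gives 0.0577 mM, 0.112 mM, 0.222 mM, 0.357 mM, 0.332 mM, a course that rises, then falls, so the second chemist wins. The counter keeps the light end: delta ends with product at 96.2 % of its charge and substrate at 0.216 %, while alpha still holds 60.5 % of its substrate, with free catalyst at 1.52 %. Gamma stands at 0.398 of the spoiling charge, so the rule, with the impurity's share taken off, estimates 54.6 % of the catalyst charged as free catalyst once gamma's substrate is used up, and gamma ends with free catalyst at 56.5 %.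

The rate constants come from no measurement; the flask was simulated.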